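## Structural features

The target, (3S,3aS,4R,7S,7aS)-7-bromo-3-{(E)-[(4S)-4-bromo-3,3-dimethylcyclohexylidene]methyl}-4,7a-dimethyloctahydro-1H-inden-4-ol, is a C20 dibromide in which a trans-fused hydrindane (ring B six-membered, ring C five-membered) and a separate cyclohexane (ring A) are joined only through one exocyclic, trisubstituted E alkene. Locants used throughout follow the target SMILES: ring A is C1 (CMe2), C2, C3 (sp2), C16, C17, C18 (CHBr); C4 is the exocyclic =CH; ring C is C5, C6, C7, C8, C15; ring B is C8, C10 (CHBr), C11, C12, C13 (carbinol), C15; C9 and C14 are the methyls on C8 and C13; the face of the hydrindane that carries C9 is the Me-face, the face that carries H15 is the H-face. Four contiguous stereocentres (C10, C8, C15, C13) line ring B and a fifth, C5, sits next to C15: the C10 bromine is equatorial on the Me-face, the C13 hydroxyl is axial on the Me-face (1,3-diaxial to C9) and the alkenyl arm on C5 lies on the H-face. The sixth centre, C18, is isolated in ring A, five bonds from C5, and cannot be relayed from the bicycle. The fragile groups are two secondary bromides that each flank a quaternary carbon (they cannot be made by SN2 and can be lost by reduction or elimination), a tertiary alcohol that can dehydrate, and an alkene that can migrate into ring A or be hydrogenated. The real difficulties are the two neopentyl C–Br bonds of defined configuration, the geometry of an alkene whose two ring CH2 neighbours (C2 and C16) differ only one atom further out, and an axial tertiary carbinol beside a ring-fusion CH that would epimerise to the cis hydrindane if C13 were ever a ketone. The key step exploits that C13 carries C14, an oxygen, C15 and C12, and that C12 lies two carbons from the ketone-level C10: this is the pattern of a tertiary α-oxy radical on C13 (from hydrogen-atom transfer to C14 of a 2-silyloxyalkene) adding to the terminal carbon of a C10 vinyl ketone, so ring B can be closed on a cyclopentanone whose two arms are already trans.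

## Logic of the disconnections

**33 from 32.** The O–Si bond on the C13 oxygen is cut last. The silyl group is the one the key step installs; kept to the end it guards the tertiary carbinol and marks the Me-face with a bulky group. Nothing is simplified in the skeleton; the forward step must be non-basic so that two secondary bromides and the alkene survive.

**32 from 29, and 29 from 18 and 28.** The C3=C4 double bond is first moved back into ring A (C3=C16) with a hydroxyl on C4, which is 29. The C3–C4 single bond is then cut between an aldehyde carbon (C4 in 18) and an alkenyl metal (C3 from 28). The cut falls here because C18 must arrive in a finished, enantiopure ring A, and because a direct carbonyl olefination at C3 offers no handle on geometry. The gain is convergence into a C12 and a C8 half, each already carrying its bromide. The forward transposition must deliver hydrogen to C16 and turn the C5 arm toward C16, and the coupling must tolerate alkyl bromides and an α-branched aldehyde.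

**28 back to 19.** The O–S bond is cut to ketone 27. The C18–H bond is then cut (27 from 26 from 25), so the bromide is traced to a bromoalkene, which comes from ketone 23 through 24. The C3 hydroxyl of 23 to 26 is a relay centre made by catalytic enantioselective reduction of 21 (giving 22), and 21 comes from 20 and 19. The gain is that the one isolated centre is reduced to a catalyst-controlled ketone reduction. The radical hydrogenation must obey the ring conformation fixed by the relay hydroxyl, and the enol triflate must form away from C2 without displacing bromide.

**18 back to 14.** The C4 oxidation level is adjusted (18 from 17), the C10–H bond is cut (17 from 16), and the bromoalkene is traced through C=N to C=O (16 from 15 from 14). C10 is flanked by the quaternary C8, so its bromide is traced to a ketone in the same way as C18. The gain is that both halogens come from ketones by the same two reactions. Hydrogen must reach C10 on the H-face so that bromine ends equatorial.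

**14 back to 11.** Three changes are undone: C–O for C–Si at C4 (14 from 13), two C–H bonds for the C7–O bond and the C6=C7 π bond (13 from 12), and the C4–C5 bond together with the O–S bond (12 from 11). One conjugate addition supplies the carbon and, through its enolate, the means to delete the C7 carbonyl while the C10 ketone is untouched. Attack on C5 must come from the H-face, and a hindered enolate must be O-sulfonylated.

**11 from 10.** The C5=C6 bond is traced to the β-silyloxy ketone. The oxygen on C5 was the control element of the starting material and is now spent. The elimination must not disturb H15, which becomes γ to the enone.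

**10 from 9.** The C12–C13 bond is cut. This opens ring B and removes the C13 stereocentre, leaving a cyclopentanone with a vinyl ketone on C8 and a 2-silyloxyvinyl group on C15, trans to each other. The forward step needs hydrogen-atom transfer to the enol ether in preference to the enone, 6-endo closure, and the silyloxy group axial on the Me-face.

**9 back to 3, 4 and 5.** The O–Si bond (9 from 8) and the C10 oxidation level (8 from 7) are adjusted, then two C–C bonds are cut in one operation: C13–C15 to 4 and C8–C10 to 5. Three simple components result. The forward step needs conjugate addition anti to the silyloxy group, aldol reaction of a tetrasubstituted enolate on the face away from the new arm, and enolisation of the methyl ketone only.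

**3 back to 1.** The C8–C9 bond is cut to 2, and the C–I bond to 1. The methyl must be in place before the three-component step so that C8 becomes quaternary in it; the coupling must be neutral because the γ-silyloxy enone is base-sensitive.

## Other disconnections considered

**Alternative 1:** The cut is the C5–C15 bond of ring C, with C4 as a formyl group and C5=C15 unsaturated. In the forward step proline condenses with the aldehyde of the prochiral dione A1, the enamine carbon adds to one of the two enantiotopic ring carbonyls, and dehydration gives the bicyclic keto enal A2 with C8 fixed. In its favour, a single catalytic step on an achiral precursor sets the quaternary centre, closes ring C, and leaves C4 as an aldehyde carbon and C10 as a ketone exactly where the endgame needs them. Against it, A2 has C13 as a plain CH2 and C15 as an sp2 carbon. The carbinol would require allylic oxidation to a C13 ketone and methyl addition, and the fusion would require a trans-selective reduction of a tetrasubstituted alkene, for which hydrindenes usually favour cis. A C13 ketone beside H15 also invites epimerisation of the fusion. The enamine of an aldehyde adding to a ketone is a less secure case than the ketone–ketone variant, and C5 would still have to be set by reduction. On step count to a bicycle and on the cost of chirality (no chiral starting material) this alternative is the better. As an ionic, metal-free ring closure it is at least the equal of a radical closure in robustness. Structurally it postpones C15, C13 and C5 to steps with weak stereocontrol, whereas the chosen plan fixes the trans arms before ring B exists and never passes through a C13 ketone.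

**Alternative 2:** The cut is the C8–C9 bond, the angular methyl being made as one bond of a cyclopropane across C8=C15. In the forward step the zinc carbenoid from Et2Zn and CH2I2, bound to the alkoxide of allylic alcohol A3, delivers CH2 to the tetrasubstituted alkene on the hydroxyl face and gives propellane A4. In its favour, hydroxyl-directed cyclopropanation is among the most predictable face-selective reactions, and C5 (with C4 as a protected CH2OH), the C10 ketal and the C13 oxygen are already in place. Against it, the methyl appears only after reductive opening of the cyclopropane, which needs the C13 ketone. The opening must break C15–C9 and not C15–C8, and must then protonate C15 to the trans fusion next to that ketone, where cis is the likely preference. The C13 methyl must afterwards be added with the hydroxyl axial, and dissolving-metal conditions must precede both bromides. The directed step itself is more predictable than the C13 selectivity of the radical closure, and that point goes to the alternative. In step economy it is worse: at least four further steps turn cyclopropane plus secondary carbinol into methyl plus tertiary carbinol, which the chosen plan reaches in one step. It also runs through the epimerisable C13 ketone that the chosen plan avoids.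

**Alternative 3:** The cuts are the ring-fusion bond C8–C15 and the C10–C11 bond, made together. In the forward step heating triene A5 lets the silyloxy diene (C11=C12–C13=C15) and the tethered (E)-nitroalkene (C8=C10) combine; ring B closes, ring C forms from the three-atom tether, and the product is A6 with nitro on C10 and a silyl enol ether at C13. In its favour, two C–C bonds, two rings and three stereocentres (C8, C10, C15) arise in one reagent-free step, the C10 heteroatom lands at the right position and on the right face, and C4 is already attached to C5. Against it, a trisubstituted nitroalkene that must create a quaternary centre is a slow dienophile, and short-tether cycloadditions of this kind are not reliably trans-selective. The nitro group cannot be exchanged for bromine at a neopentyl carbon, so it must pass through the ketone and the same bromoalkene sequence as in the chosen plan. Hydrolysis of the enol ether again gives a C13 ketone beside H15, with methyl addition still to come. In bond-forming power per step, and as a concerted, well-understood mechanism without metals, the alternative is the better or the equal. The chosen plan is the safer on stereocontrol, because its ring fusion is fixed in the substrate before closure, and it needs a simpler precursor than A5, whose stereodefined diene and nitroalkene would add several steps.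

Key step: step 6

Remark: names use the locants and the Me-face/H-face convention defined under Structural features; 9 and 10 as drawn map onto C5, C8, C13 and C15 of 33 without any change of configuration.
Remark: the carbinol carbon formed in step 3 (C10) and again in step 24 (C4) arises as a mixture of epimers; both centres are erased later and are left undefined in the SMILES.
Remark: 1 and 19 are taken as purchased compounds.

## Steps

Step 1
Reactants: 1 (R)-4-(tert-butyldimethylsilyloxy)cyclopent-2-en-1-one
Product: 2 (R)-4-(tert-butyldimethylsilyloxy)-2-iodocyclopent-2-en-1-one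
Conditions: I2, pyridine, CH2Cl2, 0 °C to rt
Reagents that add atoms: iodine, II
Why: α-Iodination of an enone by conjugate addition of pyridine, iodination of the enolate and elimination (Baylis–Hillman-type sequence); the silyloxy-bearing centre is not involved.

Step 2
Reactants: 2 (R)-4-(tert-butyldimethylsilyloxy)-2-iodocyclopent-2-en-1-one
Product: 3 (R)-4-(tert-butyldimethylsilyloxy)-2-methylcyclopent-2-en-1-one
Conditions: Me2Zn, PdCl2(dppf) (5 mol %), THF, 0 °C to rt
Reagents that add atoms: dimethylzinc, C[Zn]C
Why: Negishi coupling of the alkenyl iodide; the neutral conditions spare the base-sensitive γ-silyloxy enone.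

Step 3
Reactants: 3 (R)-4-(tert-butyldimethylsilyloxy)-2-methylcyclopent-2-en-1-one; 4 ethyl vinyl ether; 5 acrolein
Product: 7 (2S,3R,4R)-3-acetyl-4-(tert-butyldimethylsilyloxy)-2-(1-hydroxyprop-2-en-1-yl)-2-methylcyclopentan-1-one, via enol ether aldol 6 (not isolated)
Conditions: 4, t-BuLi, THF, −78 to 0 °C; CuBr·SMe2, −78 °C; then 3, −78 °C; then 5, −78 °C; 0.5 M HCl, THF, 0 °C
Reagents that add atoms: water, O
Why: Conjugate addition of the α-ethoxyvinyl cuprate (an acetyl anion equivalent) anti to the silyloxy group sets C15. The regiodefined enolate then undergoes a 1,2-aldol reaction with acrolein on the face away from the new C15 arm, which makes C8 quaternary with the two arms trans. Dilute acid in the work-up hydrolyses the ethyl enol ether to the methyl ketone, so no acid-labile group reaches the oxidation.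

Step 4
Reactants: 7 (2S,3R,4R)-3-acetyl-4-(tert-butyldimethylsilyloxy)-2-(1-hydroxyprop-2-en-1-yl)-2-methylcyclopentan-1-one
Product: 8 (2R,3R,4R)-3-acetyl-2-acryloyl-4-(tert-butyldimethylsilyloxy)-2-methylcyclopentan-1-one
Conditions: Dess–Martin periodinane, NaHCO3, CH2Cl2, 0 °C to rt
Reagents that add atoms: none
Why: Oxidation of both epimers of the allylic alcohol to the vinyl ketone under buffered, non-basic conditions; the β-silyloxy ketone and the non-enolisable 1,3-diketone are not disturbed.

Step 5
Reactants: 8 (2R,3R,4R)-3-acetyl-2-acryloyl-4-(tert-butyldimethylsilyloxy)-2-methylcyclopentan-1-one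
Product: 9 (2R,3R,4R)-2-acryloyl-4-(tert-butyldimethylsilyloxy)-2-methyl-3-[1-(triethylsilyloxy)vinyl]cyclopentan-1-one
Conditions: Et3SiOTf (1.05 equiv), i-Pr2NEt, CH2Cl2, −78 °C
Reagents that add atoms: triethylsilyl trifluoromethanesulfonate, CC[Si](CC)(CC)OS(=O)(=O)C(F)(F)F
Why: Soft enolisation with a silyl triflate and a hindered amine: the acetyl group is silylated first and loses a proton from the open CH3 and not from the crowded C15. The ring ketone is neopentyl and inductively deactivated by the acyl group on C8, and the hindered base cannot add to the vinyl ketone.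

Step 6
Reactants: 9 (2R,3R,4R)-2-acryloyl-4-(tert-butyldimethylsilyloxy)-2-methyl-3-[1-(triethylsilyloxy)vinyl]cyclopentan-1-one
Product: 10 5-(tert-butyldimethylsilyloxy)-8,13-dimethyl-13-(triethylsilyloxy)-trans-hydrindane-7,10-dione (5-O on the H-face; 13-O on the Me-face)
Conditions: Fe(acac)3 (30 mol %), PhSiH3, Na2HPO4, EtOH–(CH2OH)2, 60 °C
Reagents that add atoms: none
Why: An iron hydride formed from Fe(acac)3 and PhSiH3 transfers a hydrogen atom to C14, the CH2 terminus of the electron-rich 1,1-disubstituted silyl enol ether, which is the fastest hydrogen-atom acceptor in 9 because the electron-poor vinyl ketone is polarity-mismatched. The tertiary α-silyloxy radical at C13 is nucleophilic and adds to C12, the unsubstituted β-carbon of the vinyl ketone; the α-keto radical at C11 is reduced by divalent iron to the enolate, which ethanol protonates. The closest known reaction type is the iron-hydride reductive coupling of donor alkenes, silyl enol ethers included, with enones, used here intramolecularly. Ring B closes in the 6-endo-trig mode, since the 5-exo alternative would require attack at the α-carbon C11 of the acceptor and is electronically disfavoured. The only new stereocentre is C13: in the chair-like transition state the C–O bond takes the axial site on the Me-face, where an oxygen costs less against the angular methyl than a methyl group would, and the smaller C14 methyl takes the equatorial site next to the silyloxy group on C5. The trans ring fusion is not made in this step, because the two arms are already trans on C8 and C15 and neither centre can enolise. The step needs hydrogen-atom transfer to outrun solvolysis of the enol ether, which the phosphate buffer and the fast intramolecular trapping secure; the β-silyloxy ketone and the non-enolisable 1,3-diketone are inert in the neutral medium.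

Step 7
Reactants: 10 5-(tert-butyldimethylsilyloxy)-8,13-dimethyl-13-(triethylsilyloxy)-trans-hydrindane-7,10-dione
Product: 11 8,13-dimethyl-13-(triethylsilyloxy)-trans-hydrind-5-ene-7,10-dione (13-O on the Me-face)
Conditions: DBU, CH2Cl2, 0 °C to rt
Reagents that add atoms: none
Why: E1cB elimination of the β-silyloxy group from the cyclopentanone through the C6 enolate; mild base and short exposure leave the γ-hydrogen H15 and the tertiary silyl ether untouched.

Step 8
Reactants: 11 8,13-dimethyl-13-(triethylsilyloxy)-trans-hydrind-5-ene-7,10-dione
Product: 12 5-[(isopropoxydimethylsilyl)methyl]-8,13-dimethyl-10-oxo-13-(triethylsilyloxy)-trans-hydrind-6-en-7-yl trifluoromethanesulfonate (C5 arm on the H-face)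
Conditions: (i-PrO)Me2SiCH2MgCl (from ClCH2SiMe2(Oi-Pr) and Mg), CuBr·SMe2 (10 mol %), THF, −78 to −40 °C; then PhNTf2, −40 °C to rt
Reagents that add atoms: (chloromethyl)(isopropoxy)dimethylsilane, CC(C)O[Si](C)(C)CCl; N-phenylbis(trifluoromethanesulfonimide), O=S(=O)(N(c1ccccc1)S(=O)(=O)C(F)(F)F)C(F)(F)F
Why: Copper-catalysed conjugate addition of the silylmethyl Grignard reagent (a hydroxymethyl anion equivalent) to the enone, with O-triflation of the regiodefined magnesium enolate. The Me-face of C5 is screened by two syn-axial groups, the angular methyl and the axial C13 silyloxy group, so carbon enters on the H-face. The hindered C10 ketone does not react at low temperature.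

Step 9
Reactants: 12 5-[(isopropoxydimethylsilyl)methyl]-8,13-dimethyl-10-oxo-13-(triethylsilyloxy)-trans-hydrind-6-en-7-yl trifluoromethanesulfonate
Product: 13 5-[(isopropoxydimethylsilyl)methyl]-8,13-dimethyl-13-(triethylsilyloxy)-trans-hydrindan-10-one
Conditions: H2 (1 atm), Pd/C, Et3N, EtOAc, rt
Reagents that add atoms: none
Why: Hydrogenolysis of the enol triflate C–O bond and hydrogenation of the resulting alkene turn C7 into CH2, which is a deoxygenation of the former ketone; the amine takes up the triflic acid, and palladium does not reduce the hindered C10 ketone.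

Step 10
Reactants: 13 5-[(isopropoxydimethylsilyl)methyl]-8,13-dimethyl-13-(triethylsilyloxy)-trans-hydrindan-10-one
Product: 14 5-(hydroxymethyl)-8,13-dimethyl-13-(triethylsilyloxy)-trans-hydrindan-10-one
Conditions: 30% H2O2, KF, KHCO3, THF–MeOH, rt
Reagents that add atoms: hydrogen peroxide, OO
Why: Tamao oxidation of the alkoxysilane: the C–Si bond is replaced by C–O with retention, under mild basic peroxide that leaves the hindered ketone and the tertiary silyl ether alone.

Step 11
Reactants: 14 5-(hydroxymethyl)-8,13-dimethyl-13-(triethylsilyloxy)-trans-hydrindan-10-one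
Product: 15 hydrazone of 14 at C10
Conditions: N2H4·H2O, Et3N, EtOH, 80 °C
Reagents that add atoms: hydrazine, NN
Why: Condensation of the only carbonyl group with hydrazine; by now the C7 carbonyl is gone, so no 1,3-dicarbonyl is left to condense twice or to cleave.

Step 12
Reactants: 15 hydrazone of 14 at C10
Product: 16 10-bromo-5-(hydroxymethyl)-8,13-dimethyl-13-(triethylsilyloxy)-trans-hydrind-10-ene
Conditions: NBS, pyridine, CH2Cl2, −10 °C to rt
Reagents that add atoms: N-bromosuccinimide, O=C1CCC(=O)N1Br
Why: Barton-type vinyl halide synthesis: N-bromination, loss of HBr to the diazo compound, a second bromination and loss of N2 with a β-proton. C8 is quaternary, so the double bond can only form toward C11.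

Step 13
Reactants: 16 10-bromo-5-(hydroxymethyl)-8,13-dimethyl-13-(triethylsilyloxy)-trans-hydrind-10-ene
Product: 17 10-bromo-5-(hydroxymethyl)-8,13-dimethyl-13-(triethylsilyloxy)-trans-hydrindane (Br equatorial on the Me-face)
Conditions: Mn(dpm)3 (cat.), PhSiH3, t-BuOOH, i-PrOH, rt
Reagents that add atoms: none
Why: Hydrogen-atom-transfer hydrogenation of a haloalkene, which keeps the C–Br bond: H• adds to C11 and the α-bromo radical at C10 takes its hydrogen along the axial H-face trajectory, away from the angular methyl. Bromine therefore ends equatorial, which is also the more stable epimer.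

Step 14
Reactants: 17 10-bromo-5-(hydroxymethyl)-8,13-dimethyl-13-(triethylsilyloxy)-trans-hydrindane
Product: 18 10-bromo-8,13-dimethyl-13-(triethylsilyloxy)-trans-hydrindane-5-carbaldehyde (CHO on the H-face)
Conditions: Dess–Martin periodinane, NaHCO3, CH2Cl2, 0 °C
Reagents that add atoms: none
Why: Buffered oxidation of the primary alcohol to the aldehyde; the H-face epimer at C5 is also the thermodynamic one, so any enolisation cannot erode it.

Step 15
Reactants: 19 7,7-dimethyl-1,4-dioxaspiro[4.5]decan-8-one
Product: 20 2,2-dimethylcyclohexane-1,4-dione
Conditions: 1 M HCl, THF, rt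
Reagents that add atoms: water, O
Why: Acid-catalysed hydrolysis of the dioxolane.

Step 16
Reactants: 20 2,2-dimethylcyclohexane-1,4-dione
Product: 21 6,6-dimethylcyclohex-2-ene-1,4-dione
Conditions: IBX, DMSO–PhF, 70 °C
Reagents that add atoms: none
Why: IBX dehydrogenation of a ketone to the enone; only C16–C17 lies between two enolisable positions, C2 being blocked by the quaternary C1.

Step 17
Reactants: 21 6,6-dimethylcyclohex-2-ene-1,4-dione
Product: 22 (R)-4-hydroxy-6,6-dimethylcyclohex-2-en-1-one
Conditions: (S)-Me-CBS oxazaborolidine (20 mol %), catecholborane, toluene, −78 °C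
Reagents that add atoms: none
Why: Corey–Bakshi–Shibata reduction of the less hindered enone carbonyl (C3; the other carbonyl is flanked by the quaternary C1). With the alkenyl side as the large group and the CH2 side as the small group, the (S)-catalyst gives the (R)-carbinol. This centre is a relay that controls step 21 and is erased in step 22.

Step 18
Reactants: 22 (R)-4-hydroxy-6,6-dimethylcyclohex-2-en-1-one
Product: 23 (S)-4-hydroxy-2,2-dimethylcyclohexan-1-one
Conditions: H2 (1 atm), Rh/Al2O3, EtOAc, rt
Reagents that add atoms: none
Why: Hydrogenation of the electron-poor alkene on rhodium, which has little tendency to isomerise the allylic alcohol to the dione; the descriptor changes to S by priority only.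

Step 19
Reactants: 23 (S)-4-hydroxy-2,2-dimethylcyclohexan-1-one
Product: 24 hydrazone of 23
Conditions: N2H4·H2O, Et3N, EtOH, reflux
Reagents that add atoms: hydrazine, NN
Why: Condensation of the hindered ketone with excess hydrazine.

Step 20
Reactants: 24 hydrazone of 23
Product: 25 (S)-4-bromo-5,5-dimethylcyclohex-3-en-1-ol
Conditions: NBS, pyridine, CH2Cl2, −10 °C
Reagents that add atoms: N-bromosuccinimide, O=C1CCC(=O)N1Br
Why: Barton-type vinyl bromide synthesis as in step 12; the only β-hydrogens are on C17, so one regioisomer forms, and excess base at low temperature makes proton loss faster than any capture by the remote hydroxyl.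

Step 21
Reactants: 25 (S)-4-bromo-5,5-dimethylcyclohex-3-en-1-ol
Product: 26 (1S,4S)-4-bromo-3,3-dimethylcyclohexan-1-ol
Conditions: Mn(dpm)3 (cat.), PhSiH3, t-BuOOH, i-PrOH, rt
Reagents that add atoms: none
Why: Hydrogen-atom-transfer hydrogenation of the bromoalkene: H• adds to C17 and the C18 radical takes its hydrogen axially. The ring is locked with the C3 hydroxyl equatorial, because an axial hydroxyl would be 1,3-diaxial to a C1 methyl. Bromine therefore ends equatorial and trans to the hydroxyl, which is the S configuration at C18.

Step 22
Reactants: 26 (1S,4S)-4-bromo-3,3-dimethylcyclohexan-1-ol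
Product: 27 (S)-4-bromo-3,3-dimethylcyclohexan-1-one
Conditions: Dess–Martin periodinane, NaHCO3, CH2Cl2, 0 °C to rt
Reagents that add atoms: none
Why: Oxidation of the relay carbinol; C18 is now the only stereocentre and is not enolisable.

Step 23
Reactants: 27 (S)-4-bromo-3,3-dimethylcyclohexan-1-one
Product: 28 (S)-4-bromo-5,5-dimethylcyclohex-1-en-1-yl trifluoromethanesulfonate
Conditions: LiN(SiMe3)2, THF, −78 °C; N-(5-chloropyridin-2-yl)triflimide, −78 °C
Reagents that add atoms: N-(5-chloropyridin-2-yl)bis(trifluoromethanesulfonimide), O=S(=O)(N(c1ccc(Cl)cn1)S(=O)(=O)C(F)(F)F)C(F)(F)F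
Why: Kinetic deprotonation at C16, away from the C2 methylene that is buttressed by the gem-dimethyl carbon, followed by O-triflation with the pyridyl triflimide, which is fast at −78 °C and so outruns 1,3-alkylation of the enolate by the C18 bromide.

Step 24
Reactants: 18 10-bromo-8,13-dimethyl-13-(triethylsilyloxy)-trans-hydrindane-5-carbaldehyde; 28 (S)-4-bromo-5,5-dimethylcyclohex-1-en-1-yl trifluoromethanesulfonate
Product: 29 [10-bromo-8,13-dimethyl-13-(triethylsilyloxy)-trans-hydrindan-5-yl][(4S)-4-bromo-5,5-dimethylcyclohex-1-en-1-yl]methanol (C4 epimers)
Conditions: CrCl2, NiCl2 (1 mol %), DMF, rt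
Reagents that add atoms: none
Why: Nozaki–Hiyama–Kishi coupling: nickel-catalysed formation of the alkenylchromium reagent from the enol triflate and its addition to the hindered aldehyde. Secondary alkyl bromides, the silyl ether and the α-stereocentre C5 are inert to the reagent, and both C4 epimers are usable.

Step 25
Reactants: 29 [10-bromo-8,13-dimethyl-13-(triethylsilyloxy)-trans-hydrindan-5-yl][(4S)-4-bromo-5,5-dimethylcyclohex-1-en-1-yl]methanol
Product: 32 13-O-triethylsilyl ether of the target, via sulfonylhydrazine adduct 30 (not isolated), via allylic diazene 31 (not isolated)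
Conditions: 2-nitrobenzenesulfonylhydrazide, PPh3, DEAD, N-methylmorpholine, −30 °C; then rt
Reagents that add atoms: none
Why: Myers reductive 1,3-transposition: Mitsunobu displacement of the allylic hydroxyl by the sulfonylhydrazide, loss of the sulfinic acid on warming to give the monoalkyl diazene, and a concerted retro-ene loss of N2 that delivers hydrogen to C16 and moves the double bond to C3=C4. The C4–N bond must stand perpendicular to the ring alkene, and the hydrindanyl group then turns away from C2 (A(1,2) strain), so it ends cis to C16, which is the E isomer.

Step 26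
Reactants: 32 13-O-triethylsilyl ether of the target
Product: 33 (3S,3aS,4R,7S,7aS)-7-bromo-3-{(E)-[(4S)-4-bromo-3,3-dimethylcyclohexylidene]methyl}-4,7a-dimethyloctahydro-1H-inden-4-ol
Conditions: HF·pyridine, pyridine, THF, 0 °C to rt
Reagents that add atoms: none
Why: Fluoride cleavage of the tertiary silyl ether under buffered, non-basic conditions, so neither bromide can eliminate and the alkene does not migrate.

## Compound list

1 | (R)-4-(tert-butyldimethylsilyloxy)cyclopent-2-en-1-one | O=C1C=C[C@H](O[Si](C)(C)C(C)(C)C)C1 | starting material
2 | (R)-4-(tert-butyldimethylsilyloxy)-2-iodocyclopent-2-en-1-one | O=C1C(I)=C[C@H](O[Si](C)(C)C(C)(C)C)C1 | intermediate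
3 | (R)-4-(tert-butyldimethylsilyloxy)-2-methylcyclopent-2-en-1-one | O=C1C(C)=C[C@H](O[Si](C)(C)C(C)(C)C)C1 | intermediate
4 | ethyl vinyl ether | C=COCC | starting material
5 | acrolein | C=CC=O | starting material
6 | (2S,3R,4R)-4-(tert-butyldimethylsilyloxy)-3-(1-ethoxyvinyl)-2-(1-hydroxyprop-2-en-1-yl)-2-methylcyclopentan-1-one (carbinol epimers) | CC(C)(C)[Si](C)(C)O[C@@H]1CC(=O)[C@](C)(C(O)C=C)[C@H]1C(=C)OCC | intermediate (not isolated)
7 | (2S,3R,4R)-3-acetyl-4-(tert-butyldimethylsilyloxy)-2-(1-hydroxyprop-2-en-1-yl)-2-methylcyclopentan-1-one (carbinol epimers) | CC(C)(C)[Si](C)(C)O[C@@H]1CC(=O)[C@](C)(C(O)C=C)[C@H]1C(C)=O | intermediate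
8 | (2R,3R,4R)-3-acetyl-2-acryloyl-4-(tert-butyldimethylsilyloxy)-2-methylcyclopentan-1-one | CC(C)(C)[Si](C)(C)O[C@@H]1CC(=O)[C@](C)(C(=O)C=C)[C@H]1C(C)=O | intermediate
9 | (2R,3R,4R)-2-acryloyl-4-(tert-butyldimethylsilyloxy)-2-methyl-3-[1-(triethylsilyloxy)vinyl]cyclopentan-1-one | CC(C)(C)[Si](C)(C)O[C@@H]1CC(=O)[C@](C)(C(=O)C=C)[C@H]1C(=C)O[Si](CC)(CC)CC | intermediate
10 | 5-(tert-butyldimethylsilyloxy)-8,13-dimethyl-13-(triethylsilyloxy)-trans-hydrindane-7,10-dione (5-O on the H-face; 13-O on the Me-face) | CC(C)(C)[Si](C)(C)O[C@@H]2CC(=O)[C@]3(C)C(=O)CC[C@@](C)(O[Si](CC)(CC)CC)[C@@H]23 | intermediate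
11 | 8,13-dimethyl-13-(triethylsilyloxy)-trans-hydrind-5-ene-7,10-dione | C1=CC(=O)[C@]2(C)C(=O)CC[C@@](C)(O[Si](CC)(CC)CC)[C@@H]12 | intermediate
12 | 5-[(isopropoxydimethylsilyl)methyl]-8,13-dimethyl-10-oxo-13-(triethylsilyloxy)-trans-hydrind-6-en-7-yl trifluoromethanesulfonate (C5 arm on the H-face) | CC(C)O[Si](C)(C)C[C@@H]1C=C(OS(=O)(=O)C(F)(F)F)[C@]2(C)C(=O)CC[C@@](C)(O[Si](CC)(CC)CC)[C@@H]12 | intermediate
13 | 5-[(isopropoxydimethylsilyl)methyl]-8,13-dimethyl-13-(triethylsilyloxy)-trans-hydrindan-10-one | CC(C)O[Si](C)(C)C[C@@H]1CC[C@]2(C)C(=O)CC[C@@](C)(O[Si](CC)(CC)CC)[C@@H]12 | intermediate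
14 | 5-(hydroxymethyl)-8,13-dimethyl-13-(triethylsilyloxy)-trans-hydrindan-10-one | OC[C@@H]1CC[C@]2(C)C(=O)CC[C@@](C)(O[Si](CC)(CC)CC)[C@@H]12 | intermediate
15 | hydrazone of 14 at C10 | OC[C@@H]1CC[C@]2(C)C(=NN)CC[C@@](C)(O[Si](CC)(CC)CC)[C@@H]12 | intermediate
16 | 10-bromo-5-(hydroxymethyl)-8,13-dimethyl-13-(triethylsilyloxy)-trans-hydrind-10-ene | OC[C@@H]1CC[C@]2(C)C(Br)=CC[C@@](C)(O[Si](CC)(CC)CC)[C@@H]12 | intermediate
17 | 10-bromo-5-(hydroxymethyl)-8,13-dimethyl-13-(triethylsilyloxy)-trans-hydrindane (Br equatorial on the Me-face) | OC[C@@H]1CC[C@]2(C)[C@@H](Br)CC[C@@](C)(O[Si](CC)(CC)CC)[C@@H]12 | intermediate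
18 | 10-bromo-8,13-dimethyl-13-(triethylsilyloxy)-trans-hydrindane-5-carbaldehyde (CHO on the H-face) | O=C[C@@H]1CC[C@]2(C)[C@@H](Br)CC[C@@](C)(O[Si](CC)(CC)CC)[C@@H]12 | intermediate
19 | 7,7-dimethyl-1,4-dioxaspiro[4.5]decan-8-one | O=C1CCC2(CC1(C)C)OCCO2 | starting material
20 | 2,2-dimethylcyclohexane-1,4-dione | CC1(C)CC(=O)CCC1=O | intermediate
21 | 6,6-dimethylcyclohex-2-ene-1,4-dione | CC1(C)CC(=O)C=CC1=O | intermediate
22 | (R)-4-hydroxy-6,6-dimethylcyclohex-2-en-1-one | O[C@H]1C=CC(=O)C(C)(C)C1 | intermediate
23 | (S)-4-hydroxy-2,2-dimethylcyclohexan-1-one | O[C@H]1CCC(=O)C(C)(C)C1 | intermediate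
24 | hydrazone of 23 | O[C@H]1CCC(=NN)C(C)(C)C1 | intermediate
25 | (S)-4-bromo-5,5-dimethylcyclohex-3-en-1-ol | O[C@H]1CC=C(Br)C(C)(C)C1 | intermediate
26 | (1S,4S)-4-bromo-3,3-dimethylcyclohexan-1-ol | O[C@H]1CC[C@H](Br)C(C)(C)C1 | intermediate
27 | (S)-4-bromo-3,3-dimethylcyclohexan-1-one | O=C1CC[C@H](Br)C(C)(C)C1 | intermediate
28 | (S)-4-bromo-5,5-dimethylcyclohex-1-en-1-yl trifluoromethanesulfonate | O=S(=O)(OC1=CC[C@H](Br)C(C)(C)C1)C(F)(F)F | intermediate
29 | [10-bromo-8,13-dimethyl-13-(triethylsilyloxy)-trans-hydrindan-5-yl][(4S)-4-bromo-5,5-dimethylcyclohex-1-en-1-yl]methanol (C4 epimers) | OC([C@@H]1CC[C@]2(C)[C@@H](Br)CC[C@@](C)(O[Si](CC)(CC)CC)[C@@H]12)C3=CC[C@H](Br)C(C)(C)C3 | intermediate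
30 | N-alkyl-N-(2-nitrobenzenesulfonyl)hydrazine formed from 29 at C4 | NN(C([C@@H]1CC[C@]2(C)[C@@H](Br)CC[C@@](C)(O[Si](CC)(CC)CC)[C@@H]12)C3=CC[C@H](Br)C(C)(C)C3)S(=O)(=O)c4ccccc4[N+](=O)[O-] | intermediate (not isolated)
31 | allylic monoalkyl diazene at C4 | N=NC([C@@H]1CC[C@]2(C)[C@@H](Br)CC[C@@](C)(O[Si](CC)(CC)CC)[C@@H]12)C3=CC[C@H](Br)C(C)(C)C3 | intermediate (not isolated)
32 | 13-O-triethylsilyl ether of the target | CC1(C)C/C(=C/[C@@H]2CC[C@]3(C)[C@@H](Br)CC[C@@](C)(O[Si](CC)(CC)CC)[C@@H]23)CC[C@@H]1Br | intermediate
33 | (3S,3aS,4R,7S,7aS)-7-bromo-3-{(E)-[(4S)-4-bromo-3,3-dimethylcyclohexylidene]methyl}-4,7a-dimethyloctahydro-1H-inden-4-ol | CC1(C)C/C(=C/[C@@H]2CC[C@]3(C)[C@@H](Br)CC[C@@](C)(O)[C@@H]23)CC[C@@H]1Br | target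

## Step count and least certain steps

Total: 26 steps. Longest linear sequence: 17 steps (steps 1 to 14 and 24 to 26). The ring A branch (steps 15 to 23) has 9 steps and joins at step 24.

**Step 6 (key step).** The most likely failure is leakage of facial control at the prochiral radical carbon C13, because the preference for an axial silyloxy group rests on one 1,3-diaxial contact; premature solvolysis of the silyl enol ether in the protic medium would compound it. Fallback: dispense with the enol ether. Setting out from 8, SmI2 in THF–MeOH at −78 °C joins the same two carbons, C12 and C13, in a reductive ketone–enone cyclisation and gives the free tertiary alcohol, 5-(tert-butyldimethylsilyloxy)-13-hydroxy-8,13-dimethyl-trans-hydrindane-7,10-dione F1. Silylation with Et3SiOTf and 2,6-lutidine comes back to the route at 10. The controlling element is then a samarium-bound ketyl instead of a free radical, and no acid-labile enol ether is involved.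

**Step 5.** The most likely failure is loss of chemoselectivity in the enolisation: the ring ketone may be silylated toward C6 alongside the acetyl group. Fallback: give up the selectivity. Setting out from 8, excess Et3SiOTf and Et3N make the bis(triethylsilyl enol ether) F2. The iron-hydride closure is run on it, since the terminal enol ether is the faster hydrogen-atom acceptor and the ring enol ether has no acceptor within reach, to give the ring-closed bis-silyl compound F3. Its ring enol ether is hydrolysed with K2CO3 in methanol, and the route is rejoined at 10.

**Step 8.** The most likely failure is insufficient facial bias at C5, so that carbon enters on the Me-face and the arm ends on the wrong side. Fallback: deliver hydrogen instead of carbon from the accessible face. Setting out from 11, the same copper-catalysed addition is run with Me3SiCl to give the C5-epimeric trimethylsilyl enol ether F4. Saegusa oxidation with Pd(OAc)2 erases C5 and gives the β-substituted enone F5. Conjugate reduction with LiBH(s-Bu)3 from that same face, with PhNTf2 trapping, then places the arm on the H-face and comes back at 12.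

**Step 23.** The most likely failure is self-alkylation of the enolate, in which C16 displaces the C18 bromide to form a cyclopropane, or erosion of regiocontrol. Fallback: avoid the enolate. Setting out from 27, hydrazine gives the hydrazone F6, and I2 with tetramethylguanidine (Barton conditions) gives the vinyl iodide F7. Its CrCl2/NiCl2 coupling with 18 comes back to the route at 29.

**Step 25.** The most likely failure is poor control of alkene geometry in the retro-ene step, because the two ring CH2 neighbours of C3 differ only at the next atom; sluggish Mitsunobu displacement at the hindered carbinol is a second weakness. Fallback: a stereospecific Horner–Wittig sequence. Setting out from 17, I2, PPh3 and imidazole give the primary iodide F8; LiPPh2 followed by H2O2 gives the diphenylphosphine oxide F9. Its lithio derivative adds to ketone 27 to give the β-hydroxy phosphine oxide F10, whose diastereomers are separated. The one that leads to the E alkene is eliminated with NaH in a syn-stereospecific step, which comes back to the route at 32.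

## Further compounds

F1 | step 6 | 5-(tert-butyldimethylsilyloxy)-13-hydroxy-8,13-dimethyl-trans-hydrindane-7,10-dione | CC(C)(C)[Si](C)(C)O[C@@H]2CC(=O)[C@]3(C)C(=O)CC[C@@](C)(O)[C@@H]23
F2 | step 5 | bis(triethylsilyl enol ether) of 8 (ring enol ether C6=C7 and side-chain enol ether C13=C14) | CC(C)(C)[Si](C)(C)O[C@@H]1C=C(O[Si](CC)(CC)CC)[C@](C)(C(=O)C=C)[C@H]1C(=C)O[Si](CC)(CC)CC
F3 | step 5 | ring-closed bis-silyl compound (C7 triethylsilyl enol ether of 10) | CC(C)(C)[Si](C)(C)O[C@@H]2C=C(O[Si](CC)(CC)CC)[C@]3(C)C(=O)CC[C@@](C)(O[Si](CC)(CC)CC)[C@@H]23
F4 | step 8 | C5-epimeric C7 trimethylsilyl enol ether (arm on the Me-face) | CC(C)O[Si](C)(C)C[C@H]1C=C(O[Si](C)(C)C)[C@]2(C)C(=O)CC[C@@](C)(O[Si](CC)(CC)CC)[C@@H]12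
F5 | step 8 | 5-[(isopropoxydimethylsilyl)methyl]-8,13-dimethyl-13-(triethylsilyloxy)-trans-hydrind-5-ene-7,10-dione | CC(C)O[Si](C)(C)CC1=CC(=O)[C@]2(C)C(=O)CC[C@@](C)(O[Si](CC)(CC)CC)[C@@H]12
F6 | step 23 | hydrazone of (S)-4-bromo-3,3-dimethylcyclohexan-1-one | NN=C1CC[C@H](Br)C(C)(C)C1
F7 | step 23 | (S)-4-bromo-1-iodo-5,5-dimethylcyclohex-1-ene | IC1=CC[C@H](Br)C(C)(C)C1
F8 | step 25 | 10-bromo-5-(iodomethyl)-8,13-dimethyl-13-(triethylsilyloxy)-trans-hydrindane | IC[C@@H]1CC[C@]2(C)[C@@H](Br)CC[C@@](C)(O[Si](CC)(CC)CC)[C@@H]12
F9 | step 25 | {[10-bromo-8,13-dimethyl-13-(triethylsilyloxy)-trans-hydrindan-5-yl]methyl}diphenylphosphine oxide | O=P(C[C@@H]1CC[C@]2(C)[C@@H](Br)CC[C@@](C)(O[Si](CC)(CC)CC)[C@@H]12)(c3ccccc3)c4ccccc4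
F10 | step 25 | β-hydroxy phosphine oxide from F9 and 27 (C3 and C4 diastereomers, separated) | O=P(C([C@@H]1CC[C@]2(C)[C@@H](Br)CC[C@@](C)(O[Si](CC)(CC)CC)[C@@H]12)C3(O)CC[C@H](Br)C(C)(C)C3)(c4ccccc4)c5ccccc5
A1 | alternative 1 | 4-(1-methyl-2,6-dioxocyclohexyl)butanal | CC1(CCCC=O)C(=O)CCCC1=O
A2 | alternative 1 | (S)-7a-methyl-7-oxo-2,4,5,6,7,7a-hexahydro-1H-indene-3-carbaldehyde | O=CC1=C2CCCC(=O)[C@@]2(C)CC1
A3 | alternative 2 | allylic alcohol with the tetrasubstituted C8=C15 alkene, C10 dimethyl ketal and C5 silyloxymethyl group | CC(C)(C)[Si](C)(C)OC[C@@H]1CCC2=C1[C@H](O)CCC2(OC)OC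
A4 | alternative 2 | propellane cyclopropyl carbinol | CC(C)(C)[Si](C)(C)OC[C@@H]2CC[C@]3(C4)C(OC)(OC)CC[C@@H](O)[C@]234
A5 | alternative 3 | silyloxy diene with tethered (E)-nitroalkene | CC(C)(C)[Si](C)(C)OC[C@H](CC/C(C)=C/[N+](=O)[O-])C=C(O[Si](C)(C)C(C)(C)C)C=C
A6 | alternative 3 | trans-fused nitro hydrindene silyl enol ether | CC(C)(C)[Si](C)(C)OC[C@@H]2CC[C@]3(C)[C@@H]([N+](=O)[O-])CC=C(O[Si](C)(C)C(C)(C)C)[C@@H]23
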